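**Retrosynthetic overview**

1. Numbering: C1 is the ring carbon bearing the guaiacyl group, C7 the benzylic CH2 of the 4-hydroxyphenyl arm, and the ring oxygen joins C1 and C5. The target is the all-cis (all-equatorial) tetrahydropyranol with C1 R, C3 R, C5 S and an R carbinol at C6.
2. Feature the strategy rests on: the C3(O)–C4H2–C5(O) 1,3-dioxygen array next to the erythro C5/C6 oxygen pair is an aldol retron. It maps onto a 4,5-dihydroisoxazole (C3=N, ring CH2 = C4, O–C5) whose C5 configuration an allylic C6 silyl ether can direct.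
3. Backwards from the target: deprotection; C3 carbinol from the C3 ketone by axial hydride delivery; O–C1 bond from a 6-endo oxa-Michael addition of the C5 hydroxyl to the C1=C2 enone; C3 ketone and C5 hydroxyl from N–O cleavage of the isoxazoline.
4. The isoxazoline comes from a [3+2] cycloaddition of the styryl nitrile oxide (from O-benzylconiferaldehyde oxime) with the (R)-allylic TBS ether, which is made from (R)-epichlorohydrin and an aryl Grignard reagent followed by sulfonium ylide homologation.
5. Ring order: temporary isoxazoline (step 7), opened in step 8, then the tetrahydropyran (step 9).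

Key step: step 7

**Route**

Step 1
Reactants: 1 coniferyl aldehyde
Product: 2 (E)-3-[4-(benzyloxy)-3-methoxyphenyl]prop-2-enal
Conditions: BnBr, K2CO3, DMF, rt
Reagents that add atoms: benzyl bromide, BrCc1ccccc1
Why: Williamson etherification of the phenoxide under mild carbonate conditions that leave the enal untouched.

Step 2
Reactants: 2 (E)-3-[4-(benzyloxy)-3-methoxyphenyl]prop-2-enal
Product: 3 (1E,2E)-3-[4-(benzyloxy)-3-methoxyphenyl]prop-2-enal oxime
Conditions: NH2OH·HCl, NaOAc, EtOH/H2O, rt
Reagents that add atoms: hydroxylamine hydrochloride, Cl.NO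
Why: Oxime condensation is fast for cinnamaldehydes, and any E/Z mixture at C=N is irrelevant because both isomers give the same nitrile oxide.

Step 3
Reactants: 4 1-(benzyloxy)-4-bromobenzene; 5 (R)-epichlorohydrin
Product: 7 (2R)-1-[4-(benzyloxy)phenyl]-3-chloropropan-2-ol, via [4-(benzyloxy)phenyl]magnesium bromide 6 (not isolated)
Conditions: Mg, THF; then CuI (10 mol %), 5, −30 → 0 °C; aq NH4Cl
Reagents that add atoms: none
Why: Copper-catalysed Grignard opening (SN2) of the epoxide at its unsubstituted carbon outruns chloride displacement at low temperature, and no bond to the stereocentre is broken, so the configuration of 5 becomes that of C6.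

Step 4
Reactants: 7 (2R)-1-[4-(benzyloxy)phenyl]-3-chloropropan-2-ol
Product: 8 (2R)-2-[4-(benzyloxy)benzyl]oxirane
Conditions: NaOH, THF/H2O, rt
Reagents that add atoms: none
Why: Intramolecular Williamson reaction (3-exo-tet) of the chlorohydrin alkoxide; the C–O bond at the stereocentre is untouched, so the configuration is retained.

Step 5
Reactants: 8 (2R)-2-[4-(benzyloxy)benzyl]oxirane
Product: 10 (2R)-1-[4-(benzyloxy)phenyl]but-3-en-2-ol, via sulfonium alkoxide betaine 9 (not isolated)
Conditions: Me3S+ I− (3 equiv), n-BuLi (3 equiv), THF, −10 °C → rt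
Reagents that add atoms: trimethylsulfonium iodide, C[S+](C)C.[I-]
Why: Sulfonium ylide homologation of a terminal epoxide to an allylic alcohol: dimethylsulfonium methylide opens the epoxide at CH2, further ylide converts betaine 9 into a new ylide that undergoes α',β-elimination with loss of dimethyl sulfide, and the carbinol centre is not touched.

Step 6
Reactants: 10 (2R)-1-[4-(benzyloxy)phenyl]but-3-en-2-ol
Product: 11 tert-butyl{[(2R)-1-[4-(benzyloxy)phenyl]but-3-en-2-yl]oxy}dimethylsilane
Conditions: TBSCl, imidazole, DMF, rt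
Reagents that add atoms: tert-butyldimethylsilyl chloride, CC(C)(C)[Si](C)(C)Cl
Why: Imidazole-mediated silylation of a secondary alcohol; the silyl ether is also the group meant to occupy the inside position in the cycloaddition.

Step 7
Reactants: 3 (1E,2E)-3-[4-(benzyloxy)-3-methoxyphenyl]prop-2-enal oxime; 11 tert-butyl{[(2R)-1-[4-(benzyloxy)phenyl]but-3-en-2-yl]oxy}dimethylsilane
Product: 14 (5S)-3-[(E)-2-[4-(benzyloxy)-3-methoxyphenyl]ethenyl]-5-[(1R)-2-[4-(benzyloxy)phenyl]-1-(tert-butyldimethylsilyloxy)ethyl]-4,5-dihydroisoxazole, via hydroximoyl chloride 12 (not isolated), via nitrile oxide 13 (not isolated)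
Conditions: NCS, DMF, rt; then 11, Et3N (slow addition), CH2Cl2, 0 °C → rt
Reagents that add atoms: none
Why: N-Chlorosuccinimide chlorinates the aldoxime to hydroximoyl chloride 12, from which slow addition of Et3N releases nitrile oxide 13 at low stationary concentration, and 13 adds to the terminal alkene of 11 in a concerted, asynchronous Huisgen [3+2] cycloaddition. The closest known reaction type is the nitrile oxide cycloaddition to chiral allylic ethers used as a masked aldol. The dihydroisoxazole ring is closed by the intermolecular cycloaddition itself, C3–C4 and O–C5 forming together, with the dipole oxygen going to the substituted alkene carbon as is general for monosubstituted alkenes. The new C5 stereocentre (S) is controlled by C6 through the inside-alkoxy transition state, with the silyloxy group inside, the arylmethyl group anti to the incoming dipole and hydrogen outside, which leads to the erythro (5S,6R) adduct. The step needs π-facial selectivity, which for an acyclic allylic silyl ether of this kind is expected to be useful but not complete, so the minor threo isomer is to be removed by chromatography here. It also needs the dipole to prefer the terminal alkene over dimerisation to the furoxan and over addition to a styryl double bond, which slow base addition and the much lower dipolarophilicity of 1,2-disubstituted conjugated alkenes should secure.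

Step 8
Reactants: 14 the dihydroisoxazole from step 7
Product: 16 (1E,5S,6R)-1-[4-(benzyloxy)-3-methoxyphenyl]-7-[4-(benzyloxy)phenyl]-6-(tert-butyldimethylsilyloxy)-5-hydroxyhept-1-en-3-one, via β-hydroxy enimine 15 (not isolated)
Conditions: SmI2, THF, 0 °C; then B(OH)3, H2O, rt
Reagents that add atoms: water, O
Why: Reductive isoxazoline unmasking: divalent samarium cleaves the weak N–O bond by single-electron transfer to give β-hydroxy enimine 15, which boric acid and water hydrolyse to the ketone under conditions that spare the styryl alkene, benzyl ethers and silyl ether and are too mild for retro-aldol or epimerisation at C5.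

Step 9
Reactants: 16 the β-hydroxy enone from step 8
Product: 17 (2R,6S)-2-[4-(benzyloxy)-3-methoxyphenyl]-6-[(1R)-2-[4-(benzyloxy)phenyl]-1-(tert-butyldimethylsilyloxy)ethyl]tetrahydro-4H-pyran-4-one
Conditions: Amberlyst-15, CH2Cl2, rt
Reagents that add atoms: none
Why: Acid-promoted intramolecular oxa-Michael addition (6-endo-trig) of the C5 hydroxyl to C1 of the aryl enone is reversible, so the new C1 stereocentre (R) is set under thermodynamic control by C5, both substituents sitting equatorial on the chair (2,6-cis).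

Step 10
Reactants: 17 the 2,6-cis pyranone from step 9
Product: 18 (2R,4R,6S)-2-[4-(benzyloxy)-3-methoxyphenyl]-6-[(1R)-2-[4-(benzyloxy)phenyl]-1-(tert-butyldimethylsilyloxy)ethyl]tetrahydro-2H-pyran-4-ol
Conditions: NaBH4, MeOH/THF, −40 → 0 °C
Reagents that add atoms: none
Why: Ketone reduction by a small hydride donor, which attacks the conformationally locked diequatorial pyranone along the axial trajectory and should give the equatorial, all-cis C3 alcohol (R).

Step 11
Reactants: 18 the silyl-protected pyranol from step 10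
Product: 19 (2R,4R,6S)-2-[4-(benzyloxy)-3-methoxyphenyl]-6-[(1R)-2-[4-(benzyloxy)phenyl]-1-hydroxyethyl]tetrahydro-2H-pyran-4-ol
Conditions: Bu4NF, THF, rt
Reagents that add atoms: none
Why: Fluoride-induced desilylation of the secondary TBS ether, driven by Si–F bond formation; the benzyl ethers and the ring are inert.

Step 12
Reactants: 19 the bis(benzyl ether) diol from step 11
Product: 20 (2R,4R,6S)-2-(4-hydroxy-3-methoxyphenyl)-6-[(1R)-1-hydroxy-2-(4-hydroxyphenyl)ethyl]tetrahydro-2H-pyran-4-ol
Conditions: H2 (1 atm), Pd/C, EtOAc, rt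
Reagents that add atoms: none
Why: Heterogeneous hydrogenolysis of the two aryl benzyl ethers under neutral conditions, stopped at complete debenzylation so that the less reactive cyclic benzylic C1–O bond stays intact; no stereocentre is affected.

**Compound list**

1 | coniferyl aldehyde, (E)-3-(4-hydroxy-3-methoxyphenyl)prop-2-enal | COc1cc(/C=C/C=O)ccc1O | starting material
2 | (E)-3-[4-(benzyloxy)-3-methoxyphenyl]prop-2-enal | COc1cc(/C=C/C=O)ccc1OCc1ccccc1 | intermediate
3 | (1E,2E)-3-[4-(benzyloxy)-3-methoxyphenyl]prop-2-enal oxime | COc1cc(/C=C/C=N/O)ccc1OCc1ccccc1 | intermediate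
4 | 1-(benzyloxy)-4-bromobenzene | Brc1ccc(OCc2ccccc2)cc1 | starting material
5 | (R)-epichlorohydrin, (2R)-2-(chloromethyl)oxirane | ClC[C@H]1CO1 | starting material
6 | [4-(benzyloxy)phenyl]magnesium bromide | Br[Mg]c1ccc(OCc2ccccc2)cc1 | intermediate
7 | (2R)-1-[4-(benzyloxy)phenyl]-3-chloropropan-2-ol | ClC[C@H](O)Cc1ccc(OCc2ccccc2)cc1 | intermediate
8 | (2R)-2-[4-(benzyloxy)benzyl]oxirane | O1C[C@H]1Cc2ccc(OCc3ccccc3)cc2 | intermediate
9 | {(3R)-4-[4-(benzyloxy)phenyl]-3-oxidobutyl}dimethylsulfonium (betaine) | C[S+](C)CC[C@H]([O-])Cc1ccc(OCc2ccccc2)cc1 | intermediate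
10 | (2R)-1-[4-(benzyloxy)phenyl]but-3-en-2-ol | C=C[C@H](O)Cc1ccc(OCc2ccccc2)cc1 | intermediate
11 | tert-butyl{[(2R)-1-[4-(benzyloxy)phenyl]but-3-en-2-yl]oxy}dimethylsilane | C=C[C@H](O[Si](C)(C)C(C)(C)C)Cc1ccc(OCc2ccccc2)cc1 | intermediate
12 | (E)-3-[4-(benzyloxy)-3-methoxyphenyl]-N-hydroxyprop-2-enimidoyl chloride | COc1cc(/C=C/C(Cl)=NO)ccc1OCc1ccccc1 | intermediate
13 | (E)-3-[4-(benzyloxy)-3-methoxyphenyl]prop-2-enenitrile oxide | COc1cc(/C=C/C#[N+][O-])ccc1OCc1ccccc1 | intermediate
14 | (5S)-3-[(E)-2-[4-(benzyloxy)-3-methoxyphenyl]ethenyl]-5-[(1R)-2-[4-(benzyloxy)phenyl]-1-(tert-butyldimethylsilyloxy)ethyl]-4,5-dihydroisoxazole | COc1cc(/C=C/C2=NO[C@H]([C@H](O[Si](C)(C)C(C)(C)C)Cc3ccc(OCc4ccccc4)cc3)C2)ccc1OCc1ccccc1 | intermediate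
15 | (1E,5S,6R)-1-[4-(benzyloxy)-3-methoxyphenyl]-7-[4-(benzyloxy)phenyl]-6-(tert-butyldimethylsilyloxy)-3-iminohept-1-en-5-ol | COc1cc(/C=C/C(=N)C[C@H](O)[C@H](O[Si](C)(C)C(C)(C)C)Cc2ccc(OCc3ccccc3)cc2)ccc1OCc1ccccc1 | intermediate
16 | (1E,5S,6R)-1-[4-(benzyloxy)-3-methoxyphenyl]-7-[4-(benzyloxy)phenyl]-6-(tert-butyldimethylsilyloxy)-5-hydroxyhept-1-en-3-one | COc1cc(/C=C/C(=O)C[C@H](O)[C@H](O[Si](C)(C)C(C)(C)C)Cc2ccc(OCc3ccccc3)cc2)ccc1OCc1ccccc1 | intermediate
17 | (2R,6S)-2-[4-(benzyloxy)-3-methoxyphenyl]-6-[(1R)-2-[4-(benzyloxy)phenyl]-1-(tert-butyldimethylsilyloxy)ethyl]tetrahydro-4H-pyran-4-one | COc1cc([C@H]2CC(=O)C[C@@H]([C@H](O[Si](C)(C)C(C)(C)C)Cc3ccc(OCc4ccccc4)cc3)O2)ccc1OCc1ccccc1 | intermediate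
18 | (2R,4R,6S)-2-[4-(benzyloxy)-3-methoxyphenyl]-6-[(1R)-2-[4-(benzyloxy)phenyl]-1-(tert-butyldimethylsilyloxy)ethyl]tetrahydro-2H-pyran-4-ol | COc1cc([C@H]2C[C@@H](O)C[C@@H]([C@H](O[Si](C)(C)C(C)(C)C)Cc3ccc(OCc4ccccc4)cc3)O2)ccc1OCc1ccccc1 | intermediate
19 | (2R,4R,6S)-2-[4-(benzyloxy)-3-methoxyphenyl]-6-[(1R)-2-[4-(benzyloxy)phenyl]-1-hydroxyethyl]tetrahydro-2H-pyran-4-ol | COc1cc([C@H]2C[C@@H](O)C[C@@H]([C@H](O)Cc3ccc(OCc4ccccc4)cc3)O2)ccc1OCc1ccccc1 | intermediate
20 | (2R,4R,6S)-2-(4-hydroxy-3-methoxyphenyl)-6-[(1R)-1-hydroxy-2-(4-hydroxyphenyl)ethyl]tetrahydro-2H-pyran-4-ol | COc1cc([C@H]2C[C@@H](O)C[C@@H]([C@H](O)Cc3ccc(O)cc3)O2)ccc1O | target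

**Step count**

Total: 12 steps. Longest linear sequence: 10 steps (steps 3–12, from 4 and 5).

**Steps most likely to fail**

1. Step 7 (key cycloaddition). What may go wrong: insufficient facial discrimination at C5, because the inside-alkoxy preference of an acyclic allylic silyl ether carrying only a primary alkyl group is moderate, and loss of the conjugated dipole by dimerisation. Fallback: an open Mukaiyama aldol in place of the masked one, setting out from 11 and 2 and coming back at 16, so that 14 is bypassed. Oxidative cleavage of the vinyl group of 11 (OsO4 cat., NaIO4, 2,6-lutidine, dioxane/H2O; Lemieux–Johnson) should give (2R)-3-[4-(benzyloxy)phenyl]-2-(tert-butyldimethylsilyloxy)propanal F1. Addition of MeMgBr to 2 (THF, −78 °C) should give racemic (E)-4-[4-(benzyloxy)-3-methoxyphenyl]but-3-en-2-ol F2, which MnO2 in CH2Cl2 should oxidise to (E)-4-[4-(benzyloxy)-3-methoxyphenyl]but-3-en-2-one F3. TMSOTf and Et3N should convert this into (E)-{[4-[4-(benzyloxy)-3-methoxyphenyl]buta-1,3-dien-2-yl]oxy}trimethylsilane F4. Addition of F4 to F1 with BF3·OEt2 in CH2Cl2 at −78 °C is expected to follow the Felkin–Anh (non-chelation) course for an α-silyloxy aldehyde and to give the 5,6-anti (erythro) β-hydroxy enone 16 after work-up.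

2. Step 9 (oxa-Michael ring closure). What may go wrong: acid-promoted dehydration of the β-hydroxy ketone to the cross-conjugated dienone, an unfavourable open/closed equilibrium, or partial loss of the silyl ether on the acidic resin. Fallback: oxidative closure followed by conjugate reduction, setting out from 16 and coming back at 17. A Wacker-type cyclisation with PdCl2(MeCN)2 (cat.), CuCl, Na2HPO4 and O2 in DME forms the O–C1 bond irreversibly by oxypalladation and β-hydride elimination. It should give (2S)-6-[4-(benzyloxy)-3-methoxyphenyl]-2-[(1R)-2-[4-(benzyloxy)phenyl]-1-(tert-butyldimethylsilyloxy)ethyl]-2,3-dihydro-4H-pyran-4-one F5. Conjugate reduction with LiBH(s-Bu)3 (THF, −78 °C) should then deliver hydride to C1 along the axial trajectory of the half-chair that keeps the C5 substituent equatorial, placing the aryl group equatorial and giving the 2,6-cis pyranone 17.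

3. Step 12 (hydrogenolysis). What may go wrong: over-reduction, that is, hydrogenolytic cleavage of the benzylic C1–O ring bond activated by the para-oxygenated aryl group, competing with removal of the two benzyl groups. Fallback: non-reductive debenzylation, setting out from 19 and coming back at 20. BCl3 with pentamethylbenzene as benzyl-cation scavenger in CH2Cl2 at −78 °C should cleave both aryl benzyl ethers while the aryl methyl ether and the ring survive at that temperature. No new compound is made on the way.

**Further compounds**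

F1 | step 7 | (2R)-3-[4-(benzyloxy)phenyl]-2-(tert-butyldimethylsilyloxy)propanal | O=C[C@H](O[Si](C)(C)C(C)(C)C)Cc1ccc(OCc2ccccc2)cc1
F2 | step 7 | rac-(E)-4-[4-(benzyloxy)-3-methoxyphenyl]but-3-en-2-ol | COc1cc(/C=C/C(C)O)ccc1OCc1ccccc1
F3 | step 7 | (E)-4-[4-(benzyloxy)-3-methoxyphenyl]but-3-en-2-one | COc1cc(/C=C/C(C)=O)ccc1OCc1ccccc1
F4 | step 7 | (E)-{[4-[4-(benzyloxy)-3-methoxyphenyl]buta-1,3-dien-2-yl]oxy}trimethylsilane | COc1cc(/C=C/C(=C)O[Si](C)(C)C)ccc1OCc1ccccc1
F5 | step 9 | (2S)-6-[4-(benzyloxy)-3-methoxyphenyl]-2-[(1R)-2-[4-(benzyloxy)phenyl]-1-(tert-butyldimethylsilyloxy)ethyl]-2,3-dihydro-4H-pyran-4-one | COc1cc(C2=CC(=O)C[C@@H]([C@H](O[Si](C)(C)C(C)(C)C)Cc3ccc(OCc4ccccc4)cc3)O2)ccc1OCc1ccccc1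
F0 | step 12 | none | none
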